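**Plan**
1. Enabling feature: C20 is quaternary, carries the C21 methyl and is bonded to the quaternary C22. C20, C21 and C22 can therefore be the three carbons of a cyclopropane made from a C20=C21 methylene on ring B and a C22 carbenoid; the same event closes ring C, and later cleavage of C21–C22 leaves the methyl group.
2. Retrosynthetic cuts, in order: ring A at C9=C10 and O13–C11; C1=C2; ring E at O25–C23 and ring D at C22–C28; C3–C30; C21–C22; then C20–C22 with C21–C22 (key step); side chain at C22–C2 and C5–C3.
3. Forward order: ring B (from a 4-substituted cyclohexanone), then ring C with the cyclopropane, then rings D and E in one aldol–lactonisation, then ring A last.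
4. Stereochemistry: C17 from a chiral lithium amide desymmetrisation; C7 and C6 relayed from C17 (anti conjugate addition, axial protonation); C20 and C22 from the face-selective cyclopropanation; C3 by axial alkylation; C26 from ethyl (S)-lactate; C22 and C28 finally from the reversible aldol that only one epimer can lock by lactonisation.
5. Atoms are numbered in the order of the target SMILES (C1 = exocyclic CH2 carbon); β is the face of rings B and C that carries the C8 and C21 methyl groups.

Key step: step 17

Remark 1: C3 is formed without control in step 13, and C22 is epimerisable in 24 to 27; both are left undefined in the SMILES until they are fixed (C3 in step 19, C22 in step 21).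
Remark 2: the (R,R)-amide in step 7 is taken as the antipode that delivers the (S)-enol silane 10; if induction on this substrate runs the other way, the (S,S)-base is used. Any minor enantiomer carried forward becomes a separable diastereomer once enantiopure 5 is attached in step 19.

**Fragment 5 (C26, C27, C28, C30)**

Step 1
Reactants: 1 ethyl (S)-lactate [ethyl (2S)-2-hydroxypropanoate]
Product: 2 ethyl (2S)-2-(triethylsilyloxy)propanoate
Conditions: Et3SiCl, imidazole, CH2Cl2, 0 °C → rt
Reagents that add atoms: chlorotriethylsilane, CC[Si](Cl)(CC)CC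
Why: Silyl ether formation on the secondary alcohol; the stereocentre (later C26) is not touched.

Step 2
Reactants: 2 ethyl (2S)-2-(triethylsilyloxy)propanoate
Product: 4 triethyl{[(2S)-3-[(trimethylsilyl)methyl]but-3-en-2-yl]oxy}silane, via bis(silylmethyl) carbinol 3 (not isolated)
Conditions: Me3SiCH2MgCl (4 equiv), CeCl3 (4 equiv), THF, −78 °C → rt; then SiO2, CH2Cl2, rt
Reagents that add atoms: (trimethylsilyl)methylmagnesium chloride, C[Si](C)(C)C[Mg]Cl
Why: Double addition of the weakly basic organocerium reagent to the ester, then Peterson elimination of one silanol unit, should give the 2-substituted allylsilane (known ester-to-allylsilane conversion) without epimerising the α-oxygenated centre.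

Step 3
Reactants: 4 triethyl{[(2S)-3-[(trimethylsilyl)methyl]but-3-en-2-yl]oxy}silane
Product: 5 {[(2S)-3-(bromomethyl)but-3-en-2-yl]oxy}triethylsilane
Conditions: NBS, CH2Cl2, −78 °C
Reagents that add atoms: N-bromosuccinimide, BrN1C(=O)CCC1=O
Why: Electrophilic bromodesilylation (SE2′) of the allylsilane; bromine adds to the alkene terminus, silicon leaves, and the symmetrical 2-substituted allyl unit can give only one allylic bromide.

**Ring B and the diazo β-keto ester**

Step 4
Reactants: 6 ethyl 1,4-dioxaspiro[4.5]decane-8-carboxylate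
Product: 7 2-(1,4-dioxaspiro[4.5]decan-8-yl)propan-2-ol
Conditions: MeMgBr (2.5 equiv), THF, 0 °C → rt; aq. NH4Cl
Reagents that add atoms: methylmagnesium bromide, C[Mg]Br
Why: Double Grignard addition to the ester builds the C14 carbinol with its two methyl groups (C15, C16).

Step 5
Reactants: 7 2-(1,4-dioxaspiro[4.5]decan-8-yl)propan-2-ol
Product: 8 tert-butyl{[2-(1,4-dioxaspiro[4.5]decan-8-yl)propan-2-yl]oxy}dimethylsilane
Conditions: TBSOTf, 2,6-lutidine, CH2Cl2, 0 °C → rt
Reagents that add atoms: tert-butyldimethylsilyl trifluoromethanesulfonate, CC(C)(C)[Si](C)(C)OS(=O)(=O)C(F)(F)F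
Why: Silylation of the tertiary alcohol with the silyl triflate, done before the ketone is unmasked so that no silyl enol ether can form.

Step 6
Reactants: 8 tert-butyl{[2-(1,4-dioxaspiro[4.5]decan-8-yl)propan-2-yl]oxy}dimethylsilane
Product: 9 4-[2-(tert-butyldimethylsilyloxy)propan-2-yl]cyclohexan-1-one
Conditions: PPTS, acetone–H2O, 60 °C
Reagents that add atoms: water, O
Why: Mild acid-catalysed ketal hydrolysis; the hindered tertiary TBS ether should survive.

Step 7
Reactants: 9 4-[2-(tert-butyldimethylsilyloxy)propan-2-yl]cyclohexan-1-one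
Product: 10 tert-butyldimethyl({2-[(1S)-4-(trimethylsilyloxy)cyclohex-3-en-1-yl]propan-2-yl}oxy)silane
Conditions: LiN[(R)-CH(Me)Ph]2, LiCl, Me3SiCl, THF, −100 °C
Reagents that add atoms: chlorotrimethylsilane, C[Si](C)(C)Cl
Why: Enantiotopic deprotonation of the conformationally locked ketone by the C2-symmetric chiral lithium amide with in-situ silylation (known desymmetrisation of 4-substituted cyclohexanones) creates the C17 stereocentre by fixing on which side the enol double bond (C20=C6) lies.

Step 8
Reactants: 10 (S)-enol silane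
Product: 11 (4S)-4-[2-(tert-butyldimethylsilyloxy)propan-2-yl]cyclohex-2-en-1-one
Conditions: Pd(OAc)2 (10 mol %), O2 (1 atm), DMSO, rt
Reagents that add atoms: none
Why: Saegusa–Ito oxidation; the enol silane gives a divalent palladium enolate, β-hydride elimination from C7 forms the C6=C7 enone, and oxygen returns zerovalent palladium to the divalent state.

Step 9
Reactants: 11 (4S)-enone
Product: 12 trimethylsilyl enol ether of trans-3-methyl-4-(CMe2OTBS)cyclohexanone (C20–OSiMe3, C20=C6; C7 methyl trans to the C17 side chain)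
Conditions: MeMgBr, CuBr·SMe2 (10 mol %), Me3SiCl, HMPA, THF, −78 °C
Reagents that add atoms: methylmagnesium bromide, C[Mg]Br; chlorotrimethylsilane, C[Si](C)(C)Cl
Why: Copper-catalysed, silyl chloride-accelerated conjugate addition anti to the C17 substituent; the new centre is erased in step 10, so only the regiodefined enol silane matters.

Step 10
Reactants: 12 trans-3-methyl enol silane
Product: 13 (4S)-4-[2-(tert-butyldimethylsilyloxy)propan-2-yl]-3-methylcyclohex-2-en-1-one
Conditions: Pd(OAc)2 (10 mol %), O2 (1 atm), DMSO, 40 °C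
Reagents that add atoms: none
Why: Second Saegusa–Ito oxidation; β-hydride elimination can only involve C7–H and gives the β-methyl enone.

Step 11
Reactants: 13 β-methyl enone
Product: 14 trimethylsilyl enol ether of 4-(CMe2OTBS)-3-methyl-3-vinylcyclohexanone (C20–OSiMe3, C20=C6; at C7 vinyl trans and methyl cis to the C17 side chain)
Conditions: CH2=CHMgBr, CuBr·SMe2 (20 mol %), Me3SiCl, HMPA, THF, −78 → −40 °C
Reagents that add atoms: vinylmagnesium bromide, C=C[Mg]Br; chlorotrimethylsilane, C[Si](C)(C)Cl
Why: Silyl chloride-accelerated copper-catalysed conjugate addition to a β,β-disubstituted enone; vinyl enters anti to the bulky C17 substituent and sets the quaternary centre C7.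

Step 12
Reactants: 14 vinyl enol silane
Product: 17 4-(CMe2OTBS)-3-methyl-2-methylidene-3-vinylcyclohexan-1-one (exocyclic C6=C5), via Mannich base 15 (not isolated), via ammonium iodide 16 (not isolated)
Conditions: CH2=NMe2+ I−, CH2Cl2, rt; then MeI, Et2O; then aq. NaHCO3, CH2Cl2, rt
Reagents that add atoms: dimethyl(methylidene)ammonium iodide (Eschenmoser's salt), C=[N+](C)C.[I-]
Why: Mannich reaction of the regiodefined enol silane at C6, exhaustive N-methylation and E1cB elimination give the α-methylene ketone; C5 is introduced and no stereocentre is formed.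

Step 13
Reactants: 17 α-methylene ketone
Product: 19 methyl 2-methyl-3-(ring B)propanoate: cyclohexanone (C20=O) carrying CH2CH(CH3)CO2Me at C6 (cis to the C7 methyl, trans to vinyl), methyl and vinyl at C7, CMe2OTBS at C17; C3 epimer mixture, via enol silane adduct 18 (not isolated)
Conditions: MeCH=C(OMe)OSiMe3, Me3SiOTf (10 mol %), CH2Cl2, −78 °C; then 1 M HCl, THF, 0 °C
Reagents that add atoms: 1-methoxy-1-(trimethylsilyloxy)prop-1-ene, CC=C(OC)O[Si](C)(C)C
Why: Mukaiyama–Michael addition of the propionate silyl ketene acetal to the unhindered terminus C5; on hydrolysis the C6=C20 enol silane should be protonated axially, anti to the axial C8 methyl, which places the side chain equatorial at C6.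

Step 14
Reactants: 19 keto ester
Product: 20 methyl 2-methyl-3-(ring B)propanoate with C20=C21 exocyclic methylene in place of the ketone
Conditions: Ph3PCH3Br, KOtBu, THF, 0 °C → rt
Reagents that add atoms: methyltriphenylphosphonium bromide, C[P+](c1ccccc1)(c1ccccc1)c1ccccc1.[Br-]
Why: Wittig methylenation of the ketone in the presence of the less electrophilic ester installs C21; any enolisation at C6 is corrected by the same axial protonation.

Step 15
Reactants: 20 methylene ester
Product: 21 methyl 4-methyl-3-oxo-5-(ring B)pentanoate (β-keto ester C23–C22–C2)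
Conditions: MeOAc, LiN(iPr)2 (3 equiv each), THF, −78 °C; then 20, −78 → −20 °C
Reagents that add atoms: methyl acetate, CC(=O)OC
Why: Crossed Claisen condensation; the lithium enolate of methyl acetate acylates at the C2 ester and deprotonation of the β-keto ester drives the reaction.

Step 16
Reactants: 21 β-keto ester
Product: 22 methyl 2-diazo-4-methyl-3-oxo-5-(ring B)pentanoate (diazo group on C22)
Conditions: 4-AcNHC6H4SO2N3, Et3N, MeCN, 0 °C → rt
Reagents that add atoms: 4-acetamidobenzenesulfonyl azide, CC(=O)Nc1ccc(cc1)S(=O)(=O)N=[N+]=[N-]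
Why: Regitz diazo transfer to the active methylene C22.

**Key step and ring C**

Step 17
Reactants: 22 diazo β-keto ester
Product: 23 cyclopropane-fused keto ester: ring C (C2 ketone, C3 methyl, C22 CO2Me) trans-fused to ring B, cyclopropane C20–C21–C22 with C21 on the β face
Conditions: Cu(acac)2 (5 mol %), toluene, 110 °C, slow addition of 22
Reagents that add atoms: none
Why: Cu(acac)2 is the precatalyst for a monovalent copper species that expels N2 from the diazo ester and forms an electrophilic copper carbenoid at C22; this adds in a concerted, asynchronous [2+1] manner to the C20=C21 double bond, a known intramolecular cyclopropanation of α-diazo β-keto esters. Ring C closes in the exo mode through the tether C2–C3–C5–C6 (six-membered transition state, C22 bonding to the ring carbon C20), and the three-membered ring closes by the second bond from C22 to the exocyclic carbon C21. C20 is set by face selection: the tether leaves C6 equatorially and reaches the equatorial face of the methylenecyclohexane in a chair-like, trans-fused arrangement, while the axial face is blocked by the 1,3-diaxial C8 methyl, so C21 ends axial (β) and C22 equatorial. C22 follows from C20 because the addition is suprafacial and the cyclopropane can only be cis-fused to ring C. The step needs chemoselectivity for C20=C21 over the C7 vinyl group and over C–H insertion: the vinyl group is less nucleophilic and reachable only through a seven-membered transition state, and copper carbenoids prefer alkene addition to insertion into the allylic C6–H bond. Slow addition should keep carbene dimerisation low.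

Step 18
Reactants: 23 cyclopropane keto ester
Product: 24 ring C β-keto ester: C21 axial methyl on C20, C22–H between the C2 ketone and CO2Me; C3 and C22 undefined
Conditions: SmI2 (2.5 equiv), THF–MeOH, −78 °C
Reagents that add atoms: none
Why: Reductive opening of an acyl cyclopropane by divalent samarium; the exocyclic C21–C22 bond overlaps with the ketyl π-system while the ring-fusion bond C20–C22 lies near its nodal plane, so C21 is released and protonated to the methyl group and the enolate gives the β-keto ester.

**Rings D and E**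

Step 19
Reactants: 24 ring C β-keto ester; 5 {[(2S)-3-(bromomethyl)but-3-en-2-yl]oxy}triethylsilane
Product: 25 C3-alkylated β-keto ester: C3 quaternary with the CH2C(=CH2)CH(OTES)CH3 chain axial on the α face (C30) and the C4 methyl equatorial
Conditions: LiN(iPr)2 (2.3 equiv), THF, −78 → 0 °C; then 5, DMPU, −78 → −20 °C
Reagents that add atoms: none
Why: β-Keto ester dianion alkylation; the second deprotonation occurs at C3 and this more reactive carbon attacks the allylic bromide axially on the α face (chair-like transition state of the trans-fused ring, away from the axial C21 methyl), which sets C3.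

Step 20
Reactants: 25 C3-alkylated β-keto ester
Product: 26 keto aldehyde: C28 ketone (C30H2–C(=O)–CH(OTES)CH3) and C9 aldehyde on C7
Conditions: O3, CH2Cl2, −78 °C; then Me2S, −78 °C → rt
Reagents that add atoms: ozone, [O-][O+]=O
Why: Ozonolysis with reductive work-up cleaves both terminal alkenes, so no selectivity between them is needed: the 1,1-disubstituted one unveils the C28 ketone and the vinyl group becomes the C9 aldehyde, which step 22 turns back into the vinyl group.

Step 21
Reactants: 26 keto aldehyde
Product: 29 aldol lactone: bicyclo[3.2.1]octane (rings C and D, C2 bridging ketone) with cis-fused γ-lactone ring E, C28–OH endo, C9 aldehyde, C14–OTBS, via hydroxy ketone 27 (not isolated), via aldol hydroxy ester 28 (not isolated)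
Conditions: HF·pyridine, pyridine, THF, 0 °C; aq. NaHCO3 work-up; then DBU (0.5 equiv), toluene, rt
Reagents that add atoms: none
Why: Fluoride removes the secondary TES ether while the hindered tertiary TBS ether stays; DBU then promotes a reversible intramolecular aldol addition of C22 to the C28 ketone, necessarily on the α face where C30 holds it, and only the C28 epimer with C26 exo can lactonise (O25 onto C23), which drains the equilibrium and fixes C22 and C28; C26 is unchanged from (S)-lactate.

Step 22
Reactants: 29 aldol lactone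
Product: 30 bis-methylene lactone: C2=C1H2 on the one-carbon bridge and C9=C10H2 vinyl on C7
Conditions: Zn, CH2Br2, TiCl4 (preformed in THF, excess), CH2Cl2, 0 °C → rt
Reagents that add atoms: dibromomethane, BrCBr
Why: Takai–Lombardo methylenation; the non-basic geminal dizinc reagent activated by TiCl4 converts aldehydes and hindered, aldol-type ketones into methylene groups and leaves lactones, silyl ethers and free hydroxyl groups alone, so C1 is installed and the vinyl group is restored in one operation.

**Ring A**

Step 23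
Reactants: 30 bis-methylene lactone
Product: 31 diol: C14 tertiary carbinol free, C28–OH free
Conditions: HF·pyridine, THF, rt → 40 °C
Reagents that add atoms: none
Why: Fluoride-mediated cleavage of the tertiary TBS ether under non-basic conditions that should not disturb the lactone.

Step 24
Reactants: 31 diol
Product: 32 C14 acrylate: CMe2–O–C(=O)CH=CH2 on C17
Conditions: CH2=CHCOCl, iPr2NEt, DMAP (cat.), CH2Cl2, 0 °C → rt
Reagents that add atoms: acryloyl chloride, C=CC(=O)Cl
Why: Acylation of the exposed 2-hydroxypropan-2-yl alcohol; the C28 hydroxyl is tertiary, endo in the bicyclo[3.2.1]octane and next to the quaternary C22, and should not react.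

Step 25
Reactants: 32 C14 acrylate
Product: 33 target
Conditions: second-generation Hoveyda–Grubbs catalyst (10 mol %), toluene (2 mM), 80 °C
Reagents that add atoms: none
Why: Ring-closing metathesis between the C7 vinyl group and the acrylate forms the C9=C10 bond of the seven-membered unsaturated lactone (necessarily Z) with loss of ethene; the hindered 1,1-disubstituted C2=C1 alkene should be inert.

**Compound list**
1 | ethyl (S)-lactate | C[C@H](O)C(=O)OCC | starting material
2 | ethyl (2S)-2-(triethylsilyloxy)propanoate | C[C@H](O[Si](CC)(CC)CC)C(=O)OCC | intermediate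
3 | (3S)-3-(triethylsilyloxy)-1-(trimethylsilyl)-2-[(trimethylsilyl)methyl]butan-2-ol | C[C@H](O[Si](CC)(CC)CC)C(O)(C[Si](C)(C)C)C[Si](C)(C)C | intermediate (not isolated)
4 | triethyl{[(2S)-3-[(trimethylsilyl)methyl]but-3-en-2-yl]oxy}silane | C[C@H](O[Si](CC)(CC)CC)C(=C)C[Si](C)(C)C | intermediate
5 | {[(2S)-3-(bromomethyl)but-3-en-2-yl]oxy}triethylsilane | C[C@H](O[Si](CC)(CC)CC)C(=C)CBr | intermediate
6 | ethyl 1,4-dioxaspiro[4.5]decane-8-carboxylate | CCOC(=O)C1CCC2(CC1)OCCO2 | starting material
7 | 2-(1,4-dioxaspiro[4.5]decan-8-yl)propan-2-ol | CC(C)(O)C1CCC2(CC1)OCCO2 | intermediate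
8 | tert-butyl{[2-(1,4-dioxaspiro[4.5]decan-8-yl)propan-2-yl]oxy}dimethylsilane | CC(C)(O[Si](C)(C)C(C)(C)C)C1CCC2(CC1)OCCO2 | intermediate
9 | 4-[2-(tert-butyldimethylsilyloxy)propan-2-yl]cyclohexan-1-one | CC(C)(O[Si](C)(C)C(C)(C)C)C1CCC(=O)CC1 | intermediate
10 | (S)-enol silane of 9 | C[Si](C)(C)OC1=CC[C@@H](C(C)(C)O[Si](C)(C)C(C)(C)C)CC1 | intermediate
11 | (4S)-4-[2-(tert-butyldimethylsilyloxy)propan-2-yl]cyclohex-2-en-1-one | O=C1C=C[C@@H](C(C)(C)O[Si](C)(C)C(C)(C)C)CC1 | intermediate
12 | trans-3-methyl enol silane | C[Si](C)(C)OC1=C[C@H](C)[C@@H](C(C)(C)O[Si](C)(C)C(C)(C)C)CC1 | intermediate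
13 | (4S)-4-[2-(tert-butyldimethylsilyloxy)propan-2-yl]-3-methylcyclohex-2-en-1-one | O=C1C=C(C)[C@@H](C(C)(C)O[Si](C)(C)C(C)(C)C)CC1 | intermediate
14 | 3-methyl-3-vinyl enol silane (vinyl trans to the C17 side chain) | C[Si](C)(C)OC1=C[C@](C)(C=C)[C@@H](C(C)(C)O[Si](C)(C)C(C)(C)C)CC1 | intermediate
15 | Mannich base (C6–CH2NMe2) | O=C1C(CN(C)C)[C@](C)(C=C)[C@@H](C(C)(C)O[Si](C)(C)C(C)(C)C)CC1 | intermediate (not isolated)
16 | trimethylammonium iodide of 15 | O=C1C(C[N+](C)(C)C)[C@](C)(C=C)[C@@H](C(C)(C)O[Si](C)(C)C(C)(C)C)CC1.[I-] | intermediate (not isolated)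
17 | α-methylene ketone (C6=C5) | O=C1C(=C)[C@](C)(C=C)[C@@H](C(C)(C)O[Si](C)(C)C(C)(C)C)CC1 | intermediate
18 | enol silane Michael adduct | C[Si](C)(C)OC1=C(CC(C)C(=O)OC)[C@](C)(C=C)[C@@H](C(C)(C)O[Si](C)(C)C(C)(C)C)CC1 | intermediate (not isolated)
19 | ring B keto ester (C3 epimer mixture) | O=C1[C@@H](CC(C)C(=O)OC)[C@](C)(C=C)[C@@H](C(C)(C)O[Si](C)(C)C(C)(C)C)CC1 | intermediate
20 | ring B methylene ester | C=C1[C@@H](CC(C)C(=O)OC)[C@](C)(C=C)[C@@H](C(C)(C)O[Si](C)(C)C(C)(C)C)CC1 | intermediate
21 | ring B β-keto ester | C=C1[C@@H](CC(C)C(=O)CC(=O)OC)[C@](C)(C=C)[C@@H](C(C)(C)O[Si](C)(C)C(C)(C)C)CC1 | intermediate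
22 | ring B diazo β-keto ester (key-step precursor) | COC(=O)C(=[N+]=[N-])C(=O)C(C)C[C@H]1[C@](C)(C=C)[C@@H](C(C)(C)O[Si](C)(C)C(C)(C)C)CCC1=C | intermediate
23 | cyclopropane-fused ring C keto ester (key-step product) | O=C1C(C)C[C@H]2[C@](C)(C=C)[C@@H](C(C)(C)O[Si](C)(C)C(C)(C)C)CC[C@@]23C[C@@]13C(=O)OC | intermediate
24 | ring C β-keto ester with C21 methyl | O=C1C(C)C[C@H]2[C@](C)(C=C)[C@@H](C(C)(C)O[Si](C)(C)C(C)(C)C)CC[C@]2(C)C1C(=O)OC | intermediate
25 | C3-alkylated β-keto ester | O=C1[C@](C)(CC(=C)[C@H](C)O[Si](CC)(CC)CC)C[C@H]2[C@](C)(C=C)[C@@H](C(C)(C)O[Si](C)(C)C(C)(C)C)CC[C@]2(C)C1C(=O)OC | intermediate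
26 | keto aldehyde | O=C1[C@](C)(CC(=O)[C@H](C)O[Si](CC)(CC)CC)C[C@H]2[C@](C)(C=O)[C@@H](C(C)(C)O[Si](C)(C)C(C)(C)C)CC[C@]2(C)C1C(=O)OC | intermediate
27 | α-hydroxy ketone (C26–OH free) | O=C1[C@](C)(CC(=O)[C@H](C)O)C[C@H]2[C@](C)(C=O)[C@@H](C(C)(C)O[Si](C)(C)C(C)(C)C)CC[C@]2(C)C1C(=O)OC | intermediate (not isolated)
28 | aldol hydroxy ester (ring D closed) | O=C1[C@@]2(C)C[C@H]3[C@](C)(C=O)[C@@H](C(C)(C)O[Si](C)(C)C(C)(C)C)CC[C@]3(C)[C@]1(C(=O)OC)[C@@](O)([C@H](C)O)C2 | intermediate (not isolated)
29 | aldol lactone (rings B, C, D, E) | O=C1[C@@]2(C)C[C@H]3[C@](C)(C=O)[C@@H](C(C)(C)O[Si](C)(C)C(C)(C)C)CC[C@]3(C)[C@@]14C(=O)O[C@@H](C)[C@@]4(O)C2 | intermediate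
30 | bis-methylene lactone | C=C1[C@@]2(C)C[C@H]3[C@](C)(C=C)[C@@H](C(C)(C)O[Si](C)(C)C(C)(C)C)CC[C@]3(C)[C@@]14C(=O)O[C@@H](C)[C@@]4(O)C2 | intermediate
31 | diol | C=C1[C@@]2(C)C[C@H]3[C@](C)(C=C)[C@@H](C(C)(C)O)CC[C@]3(C)[C@@]14C(=O)O[C@@H](C)[C@@]4(O)C2 | intermediate
32 | C14 acrylate | C=C1[C@@]2(C)C[C@H]3[C@](C)(C=C)[C@@H](C(C)(C)OC(=O)C=C)CC[C@]3(C)[C@@]14C(=O)O[C@@H](C)[C@@]4(O)C2 | intermediate
33 | target | C=C1[C@@]2(C)C[C@H]3[C@]4(C)C=CC(=O)OC(C)(C)[C@H]4CC[C@]3(C)[C@@]13C(=O)O[C@@H](C)[C@@]3(O)C2 | target

Total steps: 25. Longest linear sequence: 22 steps (steps 4 to 25); steps 1 to 3 make fragment 5.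

**Steps most likely to fail**

Step 22. Attack at the C2 carbonyl, which sits between two quaternary carbons, may be too slow, so that only the aldehyde is methylenated; Lewis-acid-induced retro-aldol opening of ring D may also compete. The fallback sets out from 29 and separates the two carbonyls. One equivalent of Ph3P=CH2 at −78 °C methylenates only the aldehyde and gives the vinyl ketone F1. The small nucleophile Me3SiCH2Li with CeCl3 at −78 °C then adds to the C2 ketone and gives the β-hydroxysilane F2. Peterson elimination (KN(SiMe3)2, or HF·pyridine) can only form the exocyclic alkene and returns to the route at 30.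

Step 20. Ozone may attack the enol tautomer of the β-keto ester and degrade ring C while the two alkenes are being cleaved. The fallback sets out from 25 and masks the enol first. O-Acetylation (Ac2O, Et3N, DMAP) gives the enol acetate F3, whose electron-poor double bond should resist ozone. Ozonolysis with Me2S work-up then gives the keto aldehyde enol acetate F4. HF·pyridine followed by K2CO3 in MeOH at 0 °C removes the TES and acetyl groups, and the liberated enolate undergoes the aldol–lactonisation, so the route is rejoined at 29.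

Step 25. Initiation at the neopentyl vinyl group and at the electron-poor acrylate may be slow, so that intermolecular metathesis and catalyst decay win over ring closure. The fallback sets out from 29 and closes ring A through the O13–C11 bond instead. A Z-selective Still–Gennari olefination of the aldehyde (methyl bis(2,2,2-trifluoroethyl)phosphonoacetate, KN(SiMe3)2, 18-crown-6, −78 °C) gives the (Z)-enoate ketone F5. Takai–Lombardo methylenation of the C2 ketone gives the (Z)-enoate methylene compound F6. HF·pyridine frees the C14 carbinol and gives the hydroxy (Z)-enoate F7. Acid-catalysed lactonisation (TsOH, benzene, reflux), as known for ring A seco acids of this type, comes back to the route at 33.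

**Further compounds**
F1 | step 22 | vinyl ketone (29 with C9 aldehyde converted to vinyl, C2 ketone kept) | O=C1[C@@]2(C)C[C@H]3[C@](C)(C=C)[C@@H](C(C)(C)O[Si](C)(C)C(C)(C)C)CC[C@]3(C)[C@@]14C(=O)O[C@@H](C)[C@@]4(O)C2
F2 | step 22 | β-hydroxysilane (C2 carbinol bearing CH2SiMe3, either C2 epimer) | C[Si](C)(C)CC1(O)[C@@]2(C)C[C@H]3[C@](C)(C=C)[C@@H](C(C)(C)O[Si](C)(C)C(C)(C)C)CC[C@]3(C)[C@@]14C(=O)O[C@@H](C)[C@@]4(O)C2
F3 | step 20 | enol acetate of 25 (C2–OAc, C2=C22) | CC(=O)OC=1[C@](C)(CC(=C)[C@H](C)O[Si](CC)(CC)CC)C[C@H]2[C@](C)(C=C)[C@@H](C(C)(C)O[Si](C)(C)C(C)(C)C)CC[C@]2(C)C=1C(=O)OC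
F4 | step 20 | keto aldehyde enol acetate | CC(=O)OC=1[C@](C)(CC(=O)[C@H](C)O[Si](CC)(CC)CC)C[C@H]2[C@](C)(C=O)[C@@H](C(C)(C)O[Si](C)(C)C(C)(C)C)CC[C@]2(C)C=1C(=O)OC
F5 | step 25 | (Z)-enoate ketone (C9=C10–CO2Me, C2 ketone) | O=C1[C@@]2(C)C[C@H]3[C@](C)(/C=C\C(=O)OC)[C@@H](C(C)(C)O[Si](C)(C)C(C)(C)C)CC[C@]3(C)[C@@]14C(=O)O[C@@H](C)[C@@]4(O)C2
F6 | step 25 | (Z)-enoate methylene compound (C2=C1H2) | C=C1[C@@]2(C)C[C@H]3[C@](C)(/C=C\C(=O)OC)[C@@H](C(C)(C)O[Si](C)(C)C(C)(C)C)CC[C@]3(C)[C@@]14C(=O)O[C@@H](C)[C@@]4(O)C2
F7 | step 25 | hydroxy (Z)-enoate (C14 carbinol free) | C=C1[C@@]2(C)C[C@H]3[C@](C)(/C=C\C(=O)OC)[C@@H](C(C)(C)O)CC[C@]3(C)[C@@]14C(=O)O[C@@H](C)[C@@]4(O)C2
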